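**Plan**
- Cuts, in retrosynthetic order: O7–Si (TIPS helper); C2–C3 of the pyranone C ring (back to α-diazoketone 9); C3=N2 (back to the acetyl CH3); the aryl–prenyl bonds at C6 and C8 (back to diiodide 5); O1–C2 (back to 4-methoxybenzyl alcohol); the two C–I bonds (back to 2,4-dihydroxyacetophenone).
- Enabling feature: C2 carries O1 and the 4-methoxyphenyl B ring, so O1–C2–(B ring) is simply a p-methoxybenzyl ether of the A-ring phenol. Its OCH2 holds the most hydridic C–H bonds of the precursor and lies 1,6 to a carbene centre at C3 beside C4=O.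
- Forward order: the purchased A ring is iodinated, silylated at O7, etherified at O1 with the PMB group (C2 plus B ring) and prenylated twice. The acetyl group then becomes a diazoacetyl group, the C ring closes last by Rh-carbenoid C–H insertion, and fluoride frees O7–H.
- Stereochemistry: C2 is the only stereocentre. A chiral dirhodium catalyst sets it during ring closure by selecting the pro-S hydrogen of the OCH2 group (insertion with retention). Only one buffered, non-basic step follows.

Key step: step 6

Assumption: the sense of induction of the dirhodium prolinate on this substrate cannot be derived with certainty. Both catalyst enantiomers are commercially available; the first run shows which one delivers the (S)-flavanone, and the route is written for it.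

**Step 1**
Reactants: 1 2,4-dihydroxyacetophenone
Product: 2 1-(2,4-dihydroxy-3,5-diiodophenyl)ethan-1-one
Conditions: I2 (0.8 equiv), HIO3 (0.4 equiv), EtOH–H2O, 40 °C
Reagents that add atoms: iodine, II; iodic acid, OI(=O)=O
Why: Electrophilic aromatic iodination with I2/HIO3 as the I+ source: C3 and C5 are each ortho or para to both hydroxyl groups and are the only activated positions, whereas C6 is meta to both, so exactly two iodine atoms should enter.

**Step 2**
Reactants: 2 1-(2,4-dihydroxy-3,5-diiodophenyl)ethan-1-one
Product: 3 1-{2-hydroxy-3,5-diiodo-4-[(triisopropylsilyl)oxy]phenyl}ethan-1-one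
Conditions: TIPSOTf (1.05 equiv), 2,6-lutidine, CH2Cl2, 0 °C
Reagents that add atoms: triisopropylsilyl triflate, CC(C)[Si](OS(=O)(=O)C(F)(F)F)(C(C)C)C(C)C
Why: Regioselective O-silylation: the 2-OH is held in a hydrogen bond to the acetyl oxygen and the 4-OH is the more acidic one, so the reactive silyl triflate should cap only O4 (the later O7) despite the flanking iodines, and TIPS is chosen because it outlasts steps 3–6 and leaves under fluoride.

**Step 3**
Reactants: 3 1-{2-hydroxy-3,5-diiodo-4-[(triisopropylsilyl)oxy]phenyl}ethan-1-one; 4 (4-methoxyphenyl)methanol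
Product: 5 1-{3,5-diiodo-2-[(4-methoxybenzyl)oxy]-4-[(triisopropylsilyl)oxy]phenyl}ethan-1-one
Conditions: PPh3, DIAD, THF, 0 °C → rt
Reagents that add atoms: none
Why: Mitsunobu etherification of an acidic phenol by a primary benzylic alcohol under neutral conditions, which spare the electron-poor aryl silyl ether and bring in C2 and the whole B ring in the guise of a protecting group.

**Step 4**
Reactants: 5 1-{3,5-diiodo-2-[(4-methoxybenzyl)oxy]-4-[(triisopropylsilyl)oxy]phenyl}ethan-1-one; 6 tributyl(3-methylbut-2-en-1-yl)stannane (2.6 equiv)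
Product: 7 1-{2-[(4-methoxybenzyl)oxy]-3,5-bis(3-methylbut-2-en-1-yl)-4-[(triisopropylsilyl)oxy]phenyl}ethan-1-one
Conditions: Pd(PPh3)4 (10 mol %), DMF, 90 °C
Reagents that add atoms: none
Why: Twofold Stille coupling of aryl iodides with an allylic stannane under neutral conditions, in which bond formation at the unsubstituted terminus of the prenyl–palladium unit is favoured by the ortho-flanked aryl ligand and should give linear prenyl groups, while ketone, PMB ether and silyl ether are inert.

**Step 5**
Reactants: 7 1-{2-[(4-methoxybenzyl)oxy]-3,5-bis(3-methylbut-2-en-1-yl)-4-[(triisopropylsilyl)oxy]phenyl}ethan-1-one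
Product: 9 2-diazo-1-{2-[(4-methoxybenzyl)oxy]-3,5-bis(3-methylbut-2-en-1-yl)-4-[(triisopropylsilyl)oxy]phenyl}ethan-1-one, via trifluoroacetyl ketone 8 (not isolated)
Conditions: LiHMDS, THF, −78 °C; CF3CO2CH2CF3; dilute HCl wash; then p-ABSA, Et3N, H2O (1 equiv), MeCN, rt
Reagents that add atoms: 4-acetamidobenzenesulfonyl azide (p-ABSA), CC(=O)Nc1ccc(cc1)S(=O)(=O)N=[N+]=[N-]; 2,2,2-trifluoroethyl trifluoroacetate, O=C(OCC(F)(F)F)C(F)(F)F (its CF3CO group stays only as far as 8)
Why: Detrifluoroacetylative diazo transfer: the kinetic lithium enolate of the methyl ketone is C-acylated to the 1,3-diketone 8, whose activated CH2 accepts N2 from the sulfonyl azide and then sheds the CF3CO helper as an N-sulfonyl trifluoroacetamide, which delivers the terminal diazoketone where direct diazo transfer to a simple ketone fails.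

**Step 6**
Reactants: 9 2-diazo-1-{2-[(4-methoxybenzyl)oxy]-3,5-bis(3-methylbut-2-en-1-yl)-4-[(triisopropylsilyl)oxy]phenyl}ethan-1-one
Product: 11 (2S)-2-(4-methoxyphenyl)-6,8-bis(3-methylbut-2-en-1-yl)-7-[(triisopropylsilyl)oxy]chroman-4-one, via rhodium carbenoid 10 (not isolated)
Conditions: Rh2(DOSP)4 (1 mol %, the enantiomer that leads to (2S)-11), 2,2-dimethylbutane, 0 °C → rt, 9 added slowly by syringe pump (final 0.01 M), Ar
Reagents that add atoms: none
Why: Rh2(DOSP)4 binds the diazo carbon of 9, N2 leaves, and the electrophilic acceptor carbenoid 10 inserts through a concerted, hydride-transfer-like three-centre transition state into a C–H bond of the OCH2Ar group, which forms C3–C2 and moves the hydrogen to C3. The closest known reaction type is the dirhodium(II) arenesulfonylprolinate-catalysed intramolecular C–H insertion of o-alkoxyaryl α-diazoketones next to the ether oxygen, which gives 2-substituted chroman-4-ones in enantioenriched form. The pyranone ring closes in the 1,6-insertion mode (six-membered ring); the normally preferred 1,5-mode is void because the fifth atom is O1, which bears no hydrogen. C2 is the only new stereocentre and is controlled by the catalyst alone: its chiral pocket has to pick the pro-S hydrogen of the enantiotopic pair, and insertion with retention then gives (S). The step needs C–H insertion to win over attack of the O1 lone pair (five-membered oxonium ylide, then 1,2-benzyl shift), over cyclopropanation of the prenyl groups and over carbene dimerisation. The substrate helps in that the targeted C–H is the most hydridic one (α-oxygen plus p-anisyl), O1 is a weak donor as part of a vinylogous ester (ortho to C4=O), both prenyl groups stand meta to the carbon bearing the carbenoid side chain so that an intramolecular cyclopropane would demand a meta-bridged ring, the lipophilic TIPS and prenyl groups allow the hydrocarbon solvent in which prolinate catalysts are most selective, and slow addition at high dilution holds back all bimolecular paths.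

**Step 7**
Reactants: 11 (2S)-2-(4-methoxyphenyl)-6,8-bis(3-methylbut-2-en-1-yl)-7-[(triisopropylsilyl)oxy]chroman-4-one
Product: 12 (2S)-7-hydroxy-2-(4-methoxyphenyl)-6,8-bis(3-methylbut-2-en-1-yl)chroman-4-one (the target flavanone)
Conditions: TBAF (1.2 equiv), AcOH (1.5 equiv), THF, 0 °C
Reagents that add atoms: none
Why: Fluoride-induced cleavage of an aryl silyl ether, with acetic acid as buffer so that C3 is not enolised and the pyranone ring is not opened by a retro-oxa-Michael reaction, hence C2 keeps its configuration and the prenyl groups see no strong acid.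

**Compound list**
1 | 2,4-dihydroxyacetophenone | CC(=O)c1ccc(O)cc1O | starting material
2 | 1-(2,4-dihydroxy-3,5-diiodophenyl)ethan-1-one | CC(=O)c1cc(I)c(O)c(I)c1O | intermediate
3 | 1-{2-hydroxy-3,5-diiodo-4-[(triisopropylsilyl)oxy]phenyl}ethan-1-one | CC(=O)c1cc(I)c(O[Si](C(C)C)(C(C)C)C(C)C)c(I)c1O | intermediate
4 | (4-methoxyphenyl)methanol | COc1ccc(CO)cc1 | starting material
5 | 1-{3,5-diiodo-2-[(4-methoxybenzyl)oxy]-4-[(triisopropylsilyl)oxy]phenyl}ethan-1-one | CC(=O)c1cc(I)c(O[Si](C(C)C)(C(C)C)C(C)C)c(I)c1OCc1ccc(OC)cc1 | intermediate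
6 | tributyl(3-methylbut-2-en-1-yl)stannane | CCCC[Sn](CCCC)(CCCC)CC=C(C)C | starting material
7 | 1-{2-[(4-methoxybenzyl)oxy]-3,5-bis(3-methylbut-2-en-1-yl)-4-[(triisopropylsilyl)oxy]phenyl}ethan-1-one | CC(=O)c1cc(CC=C(C)C)c(O[Si](C(C)C)(C(C)C)C(C)C)c(CC=C(C)C)c1OCc1ccc(OC)cc1 | intermediate
8 | 4,4,4-trifluoro-1-{2-[(4-methoxybenzyl)oxy]-3,5-bis(3-methylbut-2-en-1-yl)-4-[(triisopropylsilyl)oxy]phenyl}butane-1,3-dione | COc1ccc(COc2c(C(=O)CC(=O)C(F)(F)F)cc(CC=C(C)C)c(O[Si](C(C)C)(C(C)C)C(C)C)c2CC=C(C)C)cc1 | intermediate
9 | 2-diazo-1-{2-[(4-methoxybenzyl)oxy]-3,5-bis(3-methylbut-2-en-1-yl)-4-[(triisopropylsilyl)oxy]phenyl}ethan-1-one | COc1ccc(COc2c(C(=O)C=[N+]=[N-])cc(CC=C(C)C)c(O[Si](C(C)C)(C(C)C)C(C)C)c2CC=C(C)C)cc1 | intermediate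
10 | rhodium carbenoid of 9 ([Rh] stands for the Rh2(DOSP)4 core) | COc1ccc(COc2c(C(=O)C=[Rh])cc(CC=C(C)C)c(O[Si](C(C)C)(C(C)C)C(C)C)c2CC=C(C)C)cc1 | intermediate
11 | (2S)-2-(4-methoxyphenyl)-6,8-bis(3-methylbut-2-en-1-yl)-7-[(triisopropylsilyl)oxy]chroman-4-one | COc1ccc([C@@H]2CC(=O)c3cc(CC=C(C)C)c(O[Si](C(C)C)(C(C)C)C(C)C)c(CC=C(C)C)c3O2)cc1 | intermediate
12 | (2S)-7-hydroxy-2-(4-methoxyphenyl)-6,8-bis(3-methylbut-2-en-1-yl)chroman-4-one (the target flavanone) | COc1ccc([C@@H]2CC(=O)c3cc(CC=C(C)C)c(O)c(CC=C(C)C)c3O2)cc1 | target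

Total step count: 7. Longest linear sequence: 7 steps (1 → 12).

**Steps most likely to fail**

1. Step 6. The lone pair of O1 may capture the carbenoid, followed by 1,2-migration of the benzyl group. The insertion may also drift into a stepwise hydride transfer, or the two enantiotopic hydrogens may be poorly discriminated. The fallback sets out from 7 and comes back at 11, and it builds the stereocentre by a catalytic asymmetric conjugate addition instead. The PMB ether next to the carbonyl group is cleaved under chelation control (MgBr2·OEt2, Me2S, CH2Cl2) to the o-hydroxyacetophenone F1. Condensation with DMF dimethyl acetal (toluene, 90 °C) gives the enaminone F2, and mild acid (TsOH·H2O, CH2Cl2) closes it to the chromone F3. A rhodium(I)/chiral bisphosphine-catalysed asymmetric 1,4-addition of 4-methoxyphenylboronic acid (toluene–H2O), with the ligand antipode that attacks the face leading to (S), should then give 11.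

2. Step 4. Coupling may be slow at the iodide flanked by the two bulky ether groups. Protodeiodination and transfer of the allyl unit through its substituted terminus (reverse prenylation) may compete. The fallback sets out from 1 and comes back at 7, and it replaces cross-coupling by sigmatropic C-allylation and olefin metathesis. O-allylation (allyl bromide, K2CO3, acetone) gives 4-allyloxy-2-hydroxyacetophenone F4, and aromatic Claisen rearrangement (N,N-diethylaniline, 200 °C) gives 3-allyl-2,4-dihydroxyacetophenone F5. A second O-allylation gives 3-allyl-4-allyloxy-2-hydroxyacetophenone F6, and a second Claisen rearrangement into the only free ortho position gives 3,5-diallyl-2,4-dihydroxyacetophenone F7. Silylation as in step 2 gives the 4-O-TIPS ether F8, and Mitsunobu reaction with 4 as in step 3 gives the 2-O-PMB ether F9. Twofold cross-metathesis with 2-methylbut-2-ene (Grubbs II, CH2Cl2, 40 °C) should convert both allyl groups into prenyl groups and give 7.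

3. Step 2. Silylation of the hydroxyl group wedged between two iodine atoms may be slow, with competing silylation at O2 or at the enol of the ketone. The fallback sets out from 1 and comes back at 3, and it inverts the order of events. The unhindered 4-OH of 1 is silylated first (TIPSCl, imidazole, DMF) to 1-{2-hydroxy-4-[(triisopropylsilyl)oxy]phenyl}ethan-1-one F10. The free 2-OH, which is ortho to C3 and para to C5, then directs a twofold iodination (NIS, cat. TFA, MeCN) that should give 3.

**Further compounds**
F1 | step 6 | 1-{2-hydroxy-3,5-bis(3-methylbut-2-en-1-yl)-4-[(triisopropylsilyl)oxy]phenyl}ethan-1-one | CC(=O)c1cc(CC=C(C)C)c(O[Si](C(C)C)(C(C)C)C(C)C)c(CC=C(C)C)c1O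
F2 | step 6 | (E)-3-(dimethylamino)-1-{2-hydroxy-3,5-bis(3-methylbut-2-en-1-yl)-4-[(triisopropylsilyl)oxy]phenyl}prop-2-en-1-one | CN(C)/C=C/C(=O)c1cc(CC=C(C)C)c(O[Si](C(C)C)(C(C)C)C(C)C)c(CC=C(C)C)c1O
F3 | step 6 | 6,8-bis(3-methylbut-2-en-1-yl)-7-[(triisopropylsilyl)oxy]-4H-chromen-4-one | O=c1ccoc2c(CC=C(C)C)c(O[Si](C(C)C)(C(C)C)C(C)C)c(CC=C(C)C)cc12
F4 | step 4 | 4-allyloxy-2-hydroxyacetophenone | CC(=O)c1ccc(OCC=C)cc1O
F5 | step 4 | 3-allyl-2,4-dihydroxyacetophenone | CC(=O)c1ccc(O)c(CC=C)c1O
F6 | step 4 | 3-allyl-4-allyloxy-2-hydroxyacetophenone | CC(=O)c1ccc(OCC=C)c(CC=C)c1O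
F7 | step 4 | 3,5-diallyl-2,4-dihydroxyacetophenone | CC(=O)c1cc(CC=C)c(O)c(CC=C)c1O
F8 | step 4 | 1-{3,5-diallyl-2-hydroxy-4-[(triisopropylsilyl)oxy]phenyl}ethan-1-one | CC(=O)c1cc(CC=C)c(O[Si](C(C)C)(C(C)C)C(C)C)c(CC=C)c1O
F9 | step 4 | 1-{3,5-diallyl-2-[(4-methoxybenzyl)oxy]-4-[(triisopropylsilyl)oxy]phenyl}ethan-1-one | CC(=O)c1cc(CC=C)c(O[Si](C(C)C)(C(C)C)C(C)C)c(CC=C)c1OCc1ccc(OC)cc1
F10 | step 2 | 1-{2-hydroxy-4-[(triisopropylsilyl)oxy]phenyl}ethan-1-one | CC(=O)c1ccc(O[Si](C(C)C)(C(C)C)C(C)C)cc1O
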